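**Remark on numbering.** Neolignan numbering is used: ring A is C1–C6 (OH on C4, OMe on C3/C5) and carries C7 (carbinol), C8 and C9 (methyl); ring B is C1'–C6' (ether oxygen O4' on C4', OMe on C3'/C5') and carries the propenyl group C7'=C8'–C9'. In this numbering the target is (7R,8S), which is (1R,2S) in the propanol name and the erythro (anti) diastereomer.

## Analysis of the target

- The target is an acyclic 8-O-4' neolignan: two arenes joined through the secondary aryl alkyl ether C8–O4', with no ring other than the two benzene rings.
- The feature the route is built on: ring A with C7–C8–C9 and ring B with C7'=C8'–C9' are the same C6–C3 unit, a 4-substituted 2,6-dimethoxyphenol. The target is two molecules of (E)-2,6-dimethoxy-4-propenylphenol minus two hydrogens plus one water, with O4' and OH added across C7=C8 of one of them.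
- There are two adjacent stereocentres, C7 (R, benzylic carbinol) and C8 (S, aryloxy-bearing), in the erythro relationship, and one (E)-alkene on ring B.
- C7 is a p-hydroxybenzylic alcohol: acid, or base with heat, ionises it towards a quinone methide and epimerises it.
- The propenyl styrene is electron-rich and sensitive to acid, electrophilic oxidants and unselective hydrogenation; the free phenol is easily oxidised.
- The hard points are the C8–O4' bond (a di-ortho-substituted, electron-rich phenoxide on a secondary carbon; no SNAr option) and the anti pair in one absolute sense, given that C8 can only be equilibrated at the C7 ketone level.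

## Retrosynthetic reasoning

**8 from 7.** The only change is removal of an O4 allyl group from ring A. The phenol has to be masked for the stereo-defining step, which runs in alkoxide base, and the mask must come off without acid (C7 is labile), without hydrogenolysis (propenyl) and without touching the stereocentres.

**7 from 6.** The C7–H bond is cut, leading back to racemic ketone 6. C8 in 6 is α to an aryl ketone and epimerises through the enolate, so a chiral hydrogenation catalyst can take both enantiomers of 6 to one stereoisomer of 7 by dynamic kinetic resolution. Both stereocentres are set as a pair in this one step, with no chiral-pool input.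

**6 from 5, and 5 from 4.** These are an oxidation-level adjustment at C7 and a phenol allylation. The oxidation deliberately erases C7, so all four stereoisomers of 4 converge on the single racemate 6. The C7–O bond itself is kept; only its hydrogen is exchanged.

**4 from two molecules of 2, via 3.** Here the skeleton is cut at C8–O4' and C7–O at once. In the forward direction, one-electron oxidation of 2 at an anode gives a phenoxyl radical. Pairing of O4' of one radical with C8 of another gives quinone methide 3, and hydration at C7 gives 4. This is chosen over a polar C8–O4' construction because both halves come from one unfunctionalised monomer, without a halide, an activated ring A fragment or a protecting group, and all 22 carbons are assembled in one operation. The step has to deliver O4'–C8 pairing over C8–C8' pairing, and must not oxidise 4 further.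

**2 from 1.** Conjugative isomerisation of the allyl group of the catalogue phenol 1 gives the (E)-propenyl monomer.

## Alternatives that were turned down

**Alternative 1: the textbook route (chiral pool, then chelation-controlled reduction).**
- Disconnection: C8–O4' by Mitsunobu inversion of a D-lactate ester with 2; C7–C1 by acyl substitution with a metallated, O-silylated ring A; C7–H by hydride.
- Forward key step: Zn(BH4)2 reduction of enantiopure ketone A1 through a five-membered chelate, giving the erythro alcohol.
- Why turned down: the two stereocentres are bought and built in separate operations, with a stoichiometric unnatural-series lactate. Three successive α-aryloxy carbonyl intermediates carry an acidic C8–H, so enantiopurity can erode. It needs Mitsunobu waste, an organometallic addition and about seven operations, and it ignores the identity of the two halves. It is kept only as a fallback.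

**Alternative 2: asymmetric dihydroxylation, then displacement at C8.**
- Disconnection: C8–O4' by SN2 with inversion on an activated threo diol.
- Forward key step: silyl ether A2 is dihydroxylated to the (7R,8R) diol A3; this is converted to cyclic sulfate A4 (or the epoxide) and opened with the phenoxide of 2.
- Why turned down: oxygen nucleophiles open aryl-substituted cyclic sulfates and epoxides at the benzylic carbon, and C7 is further activated by the para oxygen of ring A, so the 7-O-4' regioisomer is expected. Making C8 the only leaving group costs extra protecting steps. A hindered 2,6-dimethoxyphenoxide at a secondary carbon next to a benzylic oxygen invites E2 to the enol ether. At least seven steps.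

**Alternative 3: auxiliary-controlled glycolate aldol (C7–C8 bond).**
- Disconnection: C7–C8.
- Forward key step: anti-selective aldol of the aryloxyacetyl imide A6 with aldehyde A5 to give adduct A7 (auxiliary drawn as (S)-4-benzyl; the antipode would be used if the chosen anti protocol requires it).
- Why turned down: C9 arrives at the carboxyl oxidation level and needs three reductive steps to become methyl, in the presence of a benzylic alcohol and a styrene. The dependable boron syn-glycolate aldol gives the threo (syn) series, so the erythro target needs the less general anti-glycolate variants. A stoichiometric auxiliary and more than nine steps.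

Key step: step 2

## Route

**Step 1**
Reactants: 1 4-allyl-2,6-dimethoxyphenol
Product: 2 (E)-2,6-dimethoxy-4-(prop-1-en-1-yl)phenol
Conditions: RuClH(CO)(PPh3)3 (0.5 mol%), toluene, 80 °C; crystallisation or chromatography to remove residual Z isomer
Reagents that add atoms: none
Why: Ru–H olefin isomerisation (hydrometalation/β-hydride elimination) moves the terminal C=C one position into conjugation with the arene; the conjugated E isomer is the thermodynamic product and the free phenol is tolerated. No stereocentre is formed.

**Step 2**
Reactants: 2 (E)-2,6-dimethoxy-4-(prop-1-en-1-yl)phenol (two molecules)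
Product: 4 1-(4-hydroxy-3,5-dimethoxyphenyl)-2-{2,6-dimethoxy-4-[(E)-prop-1-en-1-yl]phenoxy}propan-1-ol as the racemic erythro/threo mixture, via quinone methide 3 (not isolated)
Conditions: graphite anode / Pt cathode, divided cell, controlled potential at the first anodic wave of 2, about 1 F per mol of 2, LiClO4, acetone / aq. AcOH–NaOAc buffer (pH 4.5) 1:1, 5 °C; stop at partial conversion and recycle 2
Reagents that add atoms: water, O
Why: Anodic one-electron oxidation of 2 with loss of a proton gives a phenoxyl radical whose spin density lies on O4, C1 and, through the propenyl group, C8; two such radicals pair O4' to C8, and the resulting quinone methide 3, which has no proton to lose at the coupling site, is captured at C7 by water in an acid-catalysed 1,6-addition that restores ring A as the free phenol. The closest known reaction type is the oxidative (chemical, enzymatic or anodic) dehydrodimerisation of 4-propenylphenols to 8-O-4' adducts with solvent capture of the quinone methide. No ring is closed. C8 is created in the radical pairing with no controlling element and is therefore racemic, and C7 is set only by substrate control in the hydration (expected to be erythro-biased for 2,6-dimethoxyaryl ethers); neither needs control here, because step 4 erases C7 and step 5 equilibrates C8, so all four stereoisomers of 4 are carried on together. The step needs regioselectivity for O4'–C8 pairing: the methoxy groups on C3 and C5 of 2 close the 8–5', 5–5' and 4-O–5' channels open to less substituted propenylphenols, which leaves 8–8' pairing (tetrahydrofuran lignans after hydration) as the one competing mode, to be separated. It also needs chemoselectivity between 2 and 4: the conjugated phenol 2 should be oxidised at a lower potential than the non-conjugated phenol of 4, so electrolysis at the first wave and to partial conversion should hold back trimers. The buffer keeps hydration of 3 fast relative to its tautomerisation to an enol ether or its capture by a second phenol, and the divided cell keeps 3 away from the cathode.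

**Step 3**
Reactants: 4 1-(4-hydroxy-3,5-dimethoxyphenyl)-2-{2,6-dimethoxy-4-[(E)-prop-1-en-1-yl]phenoxy}propan-1-ol (stereoisomer mixture)
Product: 5 1-[4-(allyloxy)-3,5-dimethoxyphenyl]-2-{2,6-dimethoxy-4-[(E)-prop-1-en-1-yl]phenoxy}propan-1-ol (racemic erythro/threo mixture)
Conditions: allyl bromide (1.3 equiv), K2CO3, acetone, 40 °C
Reagents that add atoms: allyl bromide, C=CCBr
Why: Williamson etherification; carbonate deprotonates only the phenol, so the secondary benzylic alcohol stays free. Allyl is chosen because it is inert to alkoxide base and to the C=O-selective hydrogenation of step 5 and is removed under neutral Pd(0) conditions.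

**Step 4**
Reactants: 5 1-[4-(allyloxy)-3,5-dimethoxyphenyl]-2-{2,6-dimethoxy-4-[(E)-prop-1-en-1-yl]phenoxy}propan-1-ol (stereoisomer mixture)
Product: 6 rac-1-[4-(allyloxy)-3,5-dimethoxyphenyl]-2-{2,6-dimethoxy-4-[(E)-prop-1-en-1-yl]phenoxy}propan-1-one
Conditions: Dess–Martin periodinane (1.2 equiv), CH2Cl2, 0 °C to rt
Reagents that add atoms: none
Why: Dess–Martin oxidation of a secondary benzylic alcohol; the two alkenes and the aryl ethers are inert to the reagent. Removal of the C7 stereocentre makes the four stereoisomers of 5 converge on one racemic ketone.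

**Step 5**
Reactants: 6 rac-1-[4-(allyloxy)-3,5-dimethoxyphenyl]-2-{2,6-dimethoxy-4-[(E)-prop-1-en-1-yl]phenoxy}propan-1-one
Product: 7 (1R,2S)-1-[4-(allyloxy)-3,5-dimethoxyphenyl]-2-{2,6-dimethoxy-4-[(E)-prop-1-en-1-yl]phenoxy}propan-1-ol
Conditions: trans-RuCl2[(R)-xylbinap][(R)-daipen] (0.2 mol%), t-BuOK (10 mol%), H2 (10 atm), i-PrOH/toluene 4:1, 25 °C
Reagents that add atoms: none
Why: Noyori-type asymmetric hydrogenation with dynamic kinetic resolution, a known reaction type for racemic α-alkoxy and α-aryloxy ketones: the alkoxide base racemises C8 of 6 through the enolate while the outer-sphere Ru–H/N–H catalyst reduces only C=O, so both C=C bonds should survive. This catalyst antipode (the one that gives (S)-1-arylethanols) should deliver hydride to the Si face of C7=O, which is 7R by CIP here. The (8S) enantiomer is expected to be the matched one, reacting in the conformer with C8–O4' syn to C=O and C8–H towards the incoming hydride; this is the same topological sense as the cis-selective reductions of 2-alkoxy- and 2-aryloxy-cycloalkanones with this catalyst class and corresponds to the anti (erythro) alcohol.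

**Step 6**
Reactants: 7 (1R,2S)-1-[4-(allyloxy)-3,5-dimethoxyphenyl]-2-{2,6-dimethoxy-4-[(E)-prop-1-en-1-yl]phenoxy}propan-1-ol
Product: 8 (1R,2S)-1-(4-hydroxy-3,5-dimethoxyphenyl)-2-{2,6-dimethoxy-4-[(E)-prop-1-en-1-yl]phenoxy}propan-1-ol (target)
Conditions: Pd(PPh3)4 (5 mol%), morpholine (10 equiv), THF, rt
Reagents that add atoms: none
Why: Tsuji–Trost deallylation: Pd(0) ionises the aryl allyl ether to a π-allyl complex and the phenoxide, and morpholine traps the allyl group. The medium is neutral, so C7 cannot ionise to a quinone methide, neither stereocentre is involved, and the propenyl group is not touched.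

## Compound list

1 | 4-allyl-2,6-dimethoxyphenol | C=CCc1cc(OC)c(O)c(OC)c1 | starting material
2 | (E)-2,6-dimethoxy-4-(prop-1-en-1-yl)phenol | C/C=C/c1cc(OC)c(O)c(OC)c1 | intermediate
3 | 4-(2-{2,6-dimethoxy-4-[(E)-prop-1-en-1-yl]phenoxy}propylidene)-2,6-dimethoxycyclohexa-2,5-dien-1-one (racemic quinone methide, not isolated) | C/C=C/c1cc(OC)c(OC(C)C=C2C=C(OC)C(=O)C(OC)=C2)c(OC)c1 | intermediate
4 | 1-(4-hydroxy-3,5-dimethoxyphenyl)-2-{2,6-dimethoxy-4-[(E)-prop-1-en-1-yl]phenoxy}propan-1-ol (racemic erythro + threo, all four stereoisomers) | C/C=C/c1cc(OC)c(OC(C)C(O)c2cc(OC)c(O)c(OC)c2)c(OC)c1 | intermediate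
5 | 1-[4-(allyloxy)-3,5-dimethoxyphenyl]-2-{2,6-dimethoxy-4-[(E)-prop-1-en-1-yl]phenoxy}propan-1-ol (racemic erythro + threo) | C/C=C/c1cc(OC)c(OC(C)C(O)c2cc(OC)c(OCC=C)c(OC)c2)c(OC)c1 | intermediate
6 | rac-1-[4-(allyloxy)-3,5-dimethoxyphenyl]-2-{2,6-dimethoxy-4-[(E)-prop-1-en-1-yl]phenoxy}propan-1-one | C/C=C/c1cc(OC)c(OC(C)C(=O)c2cc(OC)c(OCC=C)c(OC)c2)c(OC)c1 | intermediate
7 | (1R,2S)-1-[4-(allyloxy)-3,5-dimethoxyphenyl]-2-{2,6-dimethoxy-4-[(E)-prop-1-en-1-yl]phenoxy}propan-1-ol | C/C=C/c1cc(OC)c(O[C@@H](C)[C@H](O)c2cc(OC)c(OCC=C)c(OC)c2)c(OC)c1 | intermediate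
8 | (1R,2S)-1-(4-hydroxy-3,5-dimethoxyphenyl)-2-{2,6-dimethoxy-4-[(E)-prop-1-en-1-yl]phenoxy}propan-1-ol | C/C=C/c1cc(OC)c(O[C@@H](C)[C@H](O)c2cc(OC)c(O)c(OC)c2)c(OC)c1 | target

## Step count and least certain steps

Total step count: 6. Longest linear sequence: 6 (1 → 2 → 4 → 5 → 6 → 7 → 8). The risk is not confined to the key step: step 5 is a second real uncertainty.

**Step 2 (key step).**
- What may go wrong: the two radicals may pair through C8–C8' instead of O4'–C8, and the product phenol may be oxidised further so that chains grow by further O4–C8 pairing with monomer radicals. Both follow from the spin distribution of the radical and from an oxidation-potential gap between 2 and 4 that may be small.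
- Fallback (sets out from 2, returns at 6): the C8–O4' bond would be made by polar SN2 displacement instead of radical pairing.
  - 2 is O-alkylated with racemic 2-bromo-N-methoxy-N-methylpropanamide (a catalogue reagent; K2CO3, DMF, 50 °C) to give rac-N-methoxy-N-methyl-2-{2,6-dimethoxy-4-[(E)-prop-1-en-1-yl]phenoxy}propanamide F1.
  - Commercial 4-bromo-2,6-dimethoxyphenol is O-allylated (allyl bromide, K2CO3, acetone) to 2-(allyloxy)-5-bromo-1,3-dimethoxybenzene F2, which is converted with magnesium in THF into [4-(allyloxy)-3,5-dimethoxyphenyl]magnesium bromide F3.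
  - Addition of F3 to F1 (THF, 0 °C) gives 6, and the route continues with step 5.

**Step 5.**
- What may go wrong: diastereodifferentiation may be insufficient, with reduction running through a Felkin-type arrangement (C8–O4' anti to the incoming hydride) that leads to the threo series. Alternatively, racemisation of C8 may be slow relative to reduction, so that the mismatched enantiomer is reduced as well. The sense of diastereoselection rests on analogy with cyclic and simpler acyclic α-oxygenated ketones and is the least secure prediction in the route.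
- Fallback (sets out from 2, returns at 7): C8 is taken from the chiral pool and C7 is set by chelation control.
  - Mitsunobu etherification of 2 with methyl (R)-lactate (PPh3, DIAD, THF, inversion) gives methyl (S)-2-{2,6-dimethoxy-4-[(E)-prop-1-en-1-yl]phenoxy}propanoate F4.
  - Me(MeO)NH·HCl / i-PrMgCl (THF, −20 °C) gives (S)-N-methoxy-N-methyl-2-{2,6-dimethoxy-4-[(E)-prop-1-en-1-yl]phenoxy}propanamide F5.
  - Addition of F3 (made from F2 as above) gives (S)-1-[4-(allyloxy)-3,5-dimethoxyphenyl]-2-{2,6-dimethoxy-4-[(E)-prop-1-en-1-yl]phenoxy}propan-1-one F6.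
  - Zn(BH4)2 (Et2O, −30 °C) reduces F6 through a chelate bridging C7=O and O4', with hydride entering from the C8–H face, to give 7.

**Step 6.**
- What may go wrong: ionisation of the hindered, electron-rich aryl allyl ether may be slow, and a palladium hydride formed on prolonged reaction could move the allyl C=C into an enol ether that then needs acid for removal, which C7 does not tolerate.
- Fallback (sets out from 4, returns at 8): the phenol is masked with a fluoride-labile group instead, and the free phenol is used to drive the oxidation.
  - DDQ (dioxane, rt) oxidises the p-hydroxybenzylic alcohol of 4 to rac-1-(4-hydroxy-3,5-dimethoxyphenyl)-2-{2,6-dimethoxy-4-[(E)-prop-1-en-1-yl]phenoxy}propan-1-one F7.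
  - TIPSCl / imidazole (DMF) gives rac-1-[3,5-dimethoxy-4-(triisopropylsilyloxy)phenyl]-2-{2,6-dimethoxy-4-[(E)-prop-1-en-1-yl]phenoxy}propan-1-one F8.
  - The hydrogenation of step 5, with the base loading kept minimal, gives (1R,2S)-1-[3,5-dimethoxy-4-(triisopropylsilyloxy)phenyl]-2-{2,6-dimethoxy-4-[(E)-prop-1-en-1-yl]phenoxy}propan-1-ol F9.
  - TBAF (THF, 0 °C) gives 8.

## Further compounds

F1 | step 2 | rac-N-methoxy-N-methyl-2-{2,6-dimethoxy-4-[(E)-prop-1-en-1-yl]phenoxy}propanamide | C/C=C/c1cc(OC)c(OC(C)C(=O)N(C)OC)c(OC)c1
F2 | step 2 | 2-(allyloxy)-5-bromo-1,3-dimethoxybenzene | C=CCOc1c(OC)cc(Br)cc1OC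
F3 | step 2 | [4-(allyloxy)-3,5-dimethoxyphenyl]magnesium bromide | C=CCOc1c(OC)cc([Mg]Br)cc1OC
F4 | step 5 | methyl (S)-2-{2,6-dimethoxy-4-[(E)-prop-1-en-1-yl]phenoxy}propanoate | C/C=C/c1cc(OC)c(O[C@@H](C)C(=O)OC)c(OC)c1
F5 | step 5 | (S)-N-methoxy-N-methyl-2-{2,6-dimethoxy-4-[(E)-prop-1-en-1-yl]phenoxy}propanamide | C/C=C/c1cc(OC)c(O[C@@H](C)C(=O)N(C)OC)c(OC)c1
F6 | step 5 | (S)-1-[4-(allyloxy)-3,5-dimethoxyphenyl]-2-{2,6-dimethoxy-4-[(E)-prop-1-en-1-yl]phenoxy}propan-1-one | C/C=C/c1cc(OC)c(O[C@@H](C)C(=O)c2cc(OC)c(OCC=C)c(OC)c2)c(OC)c1
F7 | step 6 | rac-1-(4-hydroxy-3,5-dimethoxyphenyl)-2-{2,6-dimethoxy-4-[(E)-prop-1-en-1-yl]phenoxy}propan-1-one | C/C=C/c1cc(OC)c(OC(C)C(=O)c2cc(OC)c(O)c(OC)c2)c(OC)c1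
F8 | step 6 | rac-1-[3,5-dimethoxy-4-(triisopropylsilyloxy)phenyl]-2-{2,6-dimethoxy-4-[(E)-prop-1-en-1-yl]phenoxy}propan-1-one | C/C=C/c1cc(OC)c(OC(C)C(=O)c2cc(OC)c(O[Si](C(C)C)(C(C)C)C(C)C)c(OC)c2)c(OC)c1
F9 | step 6 | (1R,2S)-1-[3,5-dimethoxy-4-(triisopropylsilyloxy)phenyl]-2-{2,6-dimethoxy-4-[(E)-prop-1-en-1-yl]phenoxy}propan-1-ol | C/C=C/c1cc(OC)c(O[C@@H](C)[C@H](O)c2cc(OC)c(O[Si](C(C)C)(C(C)C)C(C)C)c(OC)c2)c(OC)c1
A1 | alternative 1 | (S)-1-[4-(tert-butyldimethylsilyloxy)-3,5-dimethoxyphenyl]-2-{2,6-dimethoxy-4-[(E)-prop-1-en-1-yl]phenoxy}propan-1-one | C/C=C/c1cc(OC)c(O[C@@H](C)C(=O)c2cc(OC)c(O[Si](C)(C)C(C)(C)C)c(OC)c2)c(OC)c1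
A2 | alternative 2 | tert-butyl{2,6-dimethoxy-4-[(E)-prop-1-en-1-yl]phenoxy}dimethylsilane | C/C=C/c1cc(OC)c(O[Si](C)(C)C(C)(C)C)c(OC)c1
A3 | alternative 2 | (1R,2R)-1-[4-(tert-butyldimethylsilyloxy)-3,5-dimethoxyphenyl]propane-1,2-diol | C[C@@H](O)[C@H](O)c1cc(OC)c(O[Si](C)(C)C(C)(C)C)c(OC)c1
A4 | alternative 2 | (4R,5R)-4-[4-(tert-butyldimethylsilyloxy)-3,5-dimethoxyphenyl]-5-methyl-1,3,2-dioxathiolane 2,2-dioxide | C[C@H]1OS(=O)(=O)O[C@@H]1c2cc(OC)c(O[Si](C)(C)C(C)(C)C)c(OC)c2
A5 | alternative 3 | 4-(allyloxy)-3,5-dimethoxybenzaldehyde | C=CCOc1c(OC)cc(C=O)cc1OC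
A6 | alternative 3 | (S)-4-benzyl-3-(2-{2,6-dimethoxy-4-[(E)-prop-1-en-1-yl]phenoxy}acetyl)oxazolidin-2-one | C/C=C/c1cc(OC)c(OCC(=O)N2[C@@H](Cc3ccccc3)COC2=O)c(OC)c1
A7 | alternative 3 | (S)-4-benzyl-3-[(2R,3R)-3-[4-(allyloxy)-3,5-dimethoxyphenyl]-3-hydroxy-2-{2,6-dimethoxy-4-[(E)-prop-1-en-1-yl]phenoxy}propanoyl]oxazolidin-2-one | C/C=C/c1cc(OC)c(O[C@@H](C(=O)N2[C@@H](Cc3ccccc3)COC2=O)[C@H](O)c2cc(OC)c(OCC=C)c(OC)c2)c(OC)c1
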